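**Retrosynthetic overview**
1. 19 ⇒ 18 by loss of one benzyl group. 18 is then cut at C3'–C8'' and at C5''–C6'', giving bromoflavone 8 (fragment 1) and γ-pyrone keto ester 16 (fragment 2), which are joined and folded in one flask.
2. Enabling feature: ring A'' is a phloroglucinol ring with the alternating oxygen pattern of a poly-β-carbonyl chain, so C8'' is a chain methylene. With ring C'' (O1''–C8a'') closed and C5''–C6'' open, C8''H2 lies between the C7'' ketone and the acceptor C8a''=C4a''(C4''=O)(C5''O2Me). It is the only doubly activated carbon; C6'' is a plain CH3, and C3' carries bromine next to the 4'-methoxy group.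
3. 16 ⇐ lateral acetylation of the 2-methyl-γ-pyrone ester 14 ⇐ oxa-Michael closure and dehydrogenation of 12 ⇐ methyl acetoacetate 11 + cinnamoyl chloride 10.
4. 8 ⇐ 5-O-demethylation of 7 ⇐ chalcone 5 ⇐ acetophenone 3, made from the symmetric phenol 2, whose symmetry places the methyl group at C6.
5. Ring order: fragment 1 has rings A and B from the start and closes ring C in step 4. Fragment 2 closes ring C'' in step 8 and ring A'' last, in step 10.

Key step: step 10

Locants: in the methylated flavone half the chromenone is C2–C8a and the aryl ring is C1'–C6'. In the apigenin half the chromenone is C2''–C8a'' and the aryl ring is C1'''–C6'''.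
Assumption: the target SMILES carries no stereodescriptor, so the C3'–C8'' axis is treated as not configured and no stereocentre has to be set.

Step 1
Reactants: 1 4-hydroxy-2,6-dimethoxybenzaldehyde
Product: 2 3,5-dimethoxy-4-methylphenol
Conditions: H2 (4 atm), 10% Pd/C, AcOH, 50 °C
Reagents that add atoms: none
Why: Catalytic hydrogenolysis of an electron-rich benzaldehyde (reduction to the benzylic alcohol, then C–O hydrogenolysis assisted by the para-hydroxy and ortho-methoxy groups) should give the methyl arene, a mirror-symmetric phenol with two equivalent free positions.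

Step 2
Reactants: 2 3,5-dimethoxy-4-methylphenol
Product: 3 1-(6-hydroxy-2,4-dimethoxy-3-methylphenyl)ethan-1-one
Conditions: Ac2O, BF3·OEt2 (solvent), 60 °C; then aq. NaOAc
Reagents that add atoms: acetic anhydride, CC(=O)OC(C)=O
Why: Friedel–Crafts acylation (or O-acylation and Fries shift) ortho to the phenol should be easy on this very electron-rich ring, and symmetry allows only one product, with the future C6 methyl group between the two methoxy groups.

Step 3
Reactants: 3 1-(6-hydroxy-2,4-dimethoxy-3-methylphenyl)ethan-1-one; 4 3-bromo-4-methoxybenzaldehyde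
Product: 5 (E)-3-(3-bromo-4-methoxyphenyl)-1-(6-hydroxy-2,4-dimethoxy-3-methylphenyl)prop-2-en-1-one
Conditions: KOH, EtOH–H2O, rt; then 1 M HCl
Reagents that add atoms: none
Why: Claisen–Schmidt condensation of a 2-hydroxyacetophenone with a non-enolisable aldehyde gives the (E)-chalcone under thermodynamic control.

Step 4
Reactants: 5 (E)-3-(3-bromo-4-methoxyphenyl)-1-(6-hydroxy-2,4-dimethoxy-3-methylphenyl)prop-2-en-1-one
Product: 7 2-(3-bromo-4-methoxyphenyl)-5,7-dimethoxy-6-methyl-4H-chromen-4-one, via flavanone 6 (not isolated)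
Conditions: I2 (10 mol %), DMSO, 130 °C
Reagents that add atoms: none
Why: Iodine/DMSO oxidative cyclisation of a 2'-hydroxychalcone (6-endo oxa-Michael closure of ring C to 6, alpha-iodination, loss of HI, re-oxidation of HI by DMSO) is unambiguous here because only one phenol is free to become O1.

Step 5
Reactants: 7 2-(3-bromo-4-methoxyphenyl)-5,7-dimethoxy-6-methyl-4H-chromen-4-one
Product: 8 2-(3-bromo-4-methoxyphenyl)-5-hydroxy-7-methoxy-6-methyl-4H-chromen-4-one
Conditions: BCl3 (1.5 equiv), CH2Cl2, −78 → 0 °C; then H2O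
Reagents that add atoms: none
Why: Chelation-controlled aryl methyl ether cleavage: BCl3 bridges the C4 carbonyl and the peri 5-methoxy oxygen, so only this methyl group is lost and the 7- and 4'-methoxy groups and the bromide stay.

Step 6
Reactants: 9 (E)-3-[4-(benzyloxy)phenyl]prop-2-enoic acid
Product: 10 (E)-3-[4-(benzyloxy)phenyl]prop-2-enoyl chloride
Conditions: (COCl)2, DMF (cat.), CH2Cl2, 0 °C → rt
Reagents that add atoms: oxalyl chloride, O=C(Cl)C(=O)Cl
Why: Acid chloride formation through the catalytic chloroiminium (Vilsmeier-type) species leaves the alkene geometry and the benzyl ether untouched.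

Step 7
Reactants: 10 (E)-3-[4-(benzyloxy)phenyl]prop-2-enoyl chloride; 11 methyl acetoacetate
Product: 12 methyl (E)-2-acetyl-5-[4-(benzyloxy)phenyl]-3-oxopent-4-enoate (enolised tricarbonyl, C2 configurationally labile)
Conditions: MgCl2, pyridine, CH2Cl2, 0 °C → rt; then 1 M HCl
Reagents that add atoms: none
Why: C-acylation of a β-keto ester by soft enolisation, in which the chelated magnesium enolate reacts at carbon and the more acidic product is held as its magnesium chelate.

Step 8
Reactants: 12 methyl (E)-2-acetyl-5-[4-(benzyloxy)phenyl]-3-oxopent-4-enoate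
Product: 14 methyl 6-[4-(benzyloxy)phenyl]-2-methyl-4-oxo-4H-pyran-3-carboxylate, via dihydropyranone 13 (not isolated)
Conditions: TFA (20 mol %), DDQ (1.3 equiv), 1,4-dioxane, 95 °C
Reagents that add atoms: none
Why: Acid-catalysed 6-endo-trig oxa-Michael addition of the acetyl enol oxygen to the enone closes ring C'' as 13, and DDQ dehydrogenation (hydride abstraction from the benzylic, oxygen-bearing carbon, as in the flavanone-to-flavone oxidation) drains the equilibrium to the γ-pyrone.

Step 9
Reactants: 14 methyl 6-[4-(benzyloxy)phenyl]-2-methyl-4-oxo-4H-pyran-3-carboxylate; 15 N-methoxy-N-methylacetamide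
Product: 16 methyl 6-[4-(benzyloxy)phenyl]-4-oxo-2-(2-oxopropyl)-4H-pyran-3-carboxylate
Conditions: LiN(SiMe3)2 (1.1 equiv), THF, −78 °C; then 15, −78 → 0 °C; then 1 M HCl
Reagents that add atoms: none
Why: Lateral (vinylogous) deprotonation of the 2-methyl group of a γ-pyrone, made more acidic by the neighbouring ester, and acylation with a Weinreb amide, whose chelated tetrahedral adduct lasts until the quench and so prevents over-reaction and early ring closure.

Step 10
Reactants: 8 2-(3-bromo-4-methoxyphenyl)-5-hydroxy-7-methoxy-6-methyl-4H-chromen-4-one; 16 methyl 6-[4-(benzyloxy)phenyl]-4-oxo-2-(2-oxopropyl)-4H-pyran-3-carboxylate (1.3 equiv)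
Product: 18 2-[4-(benzyloxy)phenyl]-5,7-dihydroxy-8-[5-(5-hydroxy-7-methoxy-6-methyl-4-oxo-4H-chromen-2-yl)-2-methoxyphenyl]-4H-chromen-4-one, via arylated keto ester 17 (not isolated)
Conditions: Pd2(dba)3 (2.5 mol %), tBuXPhos (6 mol %), K3PO4 (3.5 equiv), 1,4-dioxane, 80 °C; then KOtBu (6 equiv), THF, 25 → 60 °C; then 1 M HCl
Reagents that add atoms: none
Why: Proposed new method: K3PO4 removes a proton from C8''H2 of 16, zerovalent palladium inserts into the C3'–Br bond of 8, the carbanion (which cannot chelate) binds divalent palladium through carbon, and reductive elimination from the bulky tBuXPhos complex forms C3'–C8'' to give 17 as its enolate; KOtBu then gives access to the C6'' methyl enolate, which attacks the C5'' ester, expels methoxide and tautomerises to the phloroglucinol ring A''. The closest known reaction types are the palladium-catalysed alpha-arylation of 1,3-dicarbonyl compounds and benzyl ketones with ortho-substituted aryl bromides, and the Dieckmann closure of δ-keto esters to cyclohexane-1,3-diones and 1,3-naphthalenediols, which is the Claisen folding of a polyketide chain; what is new is their union on a γ-pyrone-masked chain. Ring A'' closes in the 6-(enolendo)-exo-trig mode, and attack on C4'' instead is excluded because it would give an anti-Bredt bicyclo[3.3.1] system. The only new stereocentre, C8'' of 17, is an acidic methine that is never configured and disappears on aromatisation. Site selectivity (C8'' against C6'' and C3'') rests on the gap of several pKa units between the doubly activated CH2 and the plain CH3, and the 8-aryl against 6-aryl question cannot arise because O1''–C8a'' already belongs to ring C''. Early ring closure of 16 is held back by the weak base of the first stage, the chelated 5-OH of 8 has no free ortho position and should be tolerated, and aromatisation makes the last stage irreversible.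

Step 11
Reactants: 18 2-[4-(benzyloxy)phenyl]-5,7-dihydroxy-8-[5-(5-hydroxy-7-methoxy-6-methyl-4-oxo-4H-chromen-2-yl)-2-methoxyphenyl]-4H-chromen-4-one
Product: 19 taiwanhomoflavone A
Conditions: H2 (1 atm), 10% Pd/C, THF–MeOH, rt
Reagents that add atoms: none
Why: Hydrogenolysis of the single benzyl aryl ether runs under mild conditions that the C2=C3 bonds of flavones routinely survive.

**Compound list**
1 | 4-hydroxy-2,6-dimethoxybenzaldehyde | COc1cc(O)cc(OC)c1C=O | starting material
2 | 3,5-dimethoxy-4-methylphenol | COc1cc(O)cc(OC)c1C | intermediate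
3 | 1-(6-hydroxy-2,4-dimethoxy-3-methylphenyl)ethan-1-one | CC(=O)c1c(O)cc(OC)c(C)c1OC | intermediate
4 | 3-bromo-4-methoxybenzaldehyde | COc1ccc(C=O)cc1Br | starting material
5 | (E)-3-(3-bromo-4-methoxyphenyl)-1-(6-hydroxy-2,4-dimethoxy-3-methylphenyl)prop-2-en-1-one | COc1ccc(/C=C/C(=O)c2c(O)cc(OC)c(C)c2OC)cc1Br | intermediate
6 | 2-(3-bromo-4-methoxyphenyl)-5,7-dimethoxy-6-methylchroman-4-one (racemic, not isolated) | COc1ccc(C2CC(=O)c3c(OC)c(C)c(OC)cc3O2)cc1Br | intermediate
7 | 2-(3-bromo-4-methoxyphenyl)-5,7-dimethoxy-6-methyl-4H-chromen-4-one | COc1ccc(-c2cc(=O)c3c(OC)c(C)c(OC)cc3o2)cc1Br | intermediate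
8 | 2-(3-bromo-4-methoxyphenyl)-5-hydroxy-7-methoxy-6-methyl-4H-chromen-4-one | COc1ccc(-c2cc(=O)c3c(O)c(C)c(OC)cc3o2)cc1Br | intermediate
9 | (E)-3-[4-(benzyloxy)phenyl]prop-2-enoic acid | OC(=O)/C=C/c1ccc(OCc2ccccc2)cc1 | starting material
10 | (E)-3-[4-(benzyloxy)phenyl]prop-2-enoyl chloride | ClC(=O)/C=C/c1ccc(OCc2ccccc2)cc1 | intermediate
11 | methyl acetoacetate | CC(=O)CC(=O)OC | starting material
12 | methyl (E)-2-acetyl-5-[4-(benzyloxy)phenyl]-3-oxopent-4-enoate (C2 labile) | CC(=O)C(C(=O)OC)C(=O)/C=C/c1ccc(OCc2ccccc2)cc1 | intermediate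
13 | methyl 2-[4-(benzyloxy)phenyl]-6-methyl-4-oxo-3,4-dihydro-2H-pyran-5-carboxylate (racemic, not isolated) | CC1=C(C(=O)OC)C(=O)CC(O1)c1ccc(OCc2ccccc2)cc1 | intermediate
14 | methyl 6-[4-(benzyloxy)phenyl]-2-methyl-4-oxo-4H-pyran-3-carboxylate | CC1=C(C(=O)OC)C(=O)C=C(O1)c1ccc(OCc2ccccc2)cc1 | intermediate
15 | N-methoxy-N-methylacetamide | CC(=O)N(C)OC | starting material
16 | methyl 6-[4-(benzyloxy)phenyl]-4-oxo-2-(2-oxopropyl)-4H-pyran-3-carboxylate | CC(=O)CC1=C(C(=O)OC)C(=O)C=C(O1)c1ccc(OCc2ccccc2)cc1 | intermediate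
17 | methyl 6-[4-(benzyloxy)phenyl]-2-{1-[5-(5-hydroxy-7-methoxy-6-methyl-4-oxo-4H-chromen-2-yl)-2-methoxyphenyl]-2-oxopropyl}-4-oxo-4H-pyran-3-carboxylate (methine not configured, not isolated) | COc1ccc(-c2cc(=O)c3c(O)c(C)c(OC)cc3o2)cc1C(C(C)=O)C1=C(C(=O)OC)C(=O)C=C(O1)c1ccc(OCc2ccccc2)cc1 | intermediate
18 | 2-[4-(benzyloxy)phenyl]-5,7-dihydroxy-8-[5-(5-hydroxy-7-methoxy-6-methyl-4-oxo-4H-chromen-2-yl)-2-methoxyphenyl]-4H-chromen-4-one | COc1ccc(-c2cc(=O)c3c(O)c(C)c(OC)cc3o2)cc1-c1c(O)cc(O)c2c(=O)cc(-c3ccc(OCc4ccccc4)cc3)oc12 | intermediate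
19 | taiwanhomoflavone A | COc1ccc(-c2cc(=O)c3c(O)c(C)c(OC)cc3o2)cc1-c1c(O)cc(O)c2c(=O)cc(-c3ccc(O)cc3)oc12 | target

Total step count: 11. Longest linear sequence: 7 (steps 1–5, 10, 11).

**Steps most likely to fail**

Step 10 (Proposed new method). Several things may go wrong:
- Reductive elimination from the hindered, stabilised palladium enolate may be slow, so that hydrodebromination takes over.
- The enolate oxygen may attack the ester and release methoxide, which can open ring C''.
- The arylated ketone may be deacetylated before it folds.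

The fallback is known chemistry, a Suzuki–Miyaura coupling of two finished flavones; it sets out from 8 and comes back at 19. Miyaura borylation of 8 (B2pin2, Pd(dppf)Cl2, KOAc, 1,4-dioxane, 90 °C) should give the 3'-pinacol boronate F1. Purchased apigenin F2 is benzylated on all three phenols (BnBr, K2CO3, DMF, 80 °C) to 5,7,4'-tri-O-benzylapigenin F3. Iodination (N-iodosuccinimide, cat. TFA, CH2Cl2–MeCN) should go to C8, the usual site in fully O-alkylated 5,7-dioxygenated flavones, and give the 8-iodide F4. Coupling of F1 with F4 (Pd(PPh3)4, K2CO3, DMF–H2O, 90 °C) forms the same C3'–C8'' bond in the tri-O-benzyl biflavone F5. Hydrogenolysis under the conditions of step 11 removes the three benzyl groups and gives 19.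

Step 9. The lateral carbanion may condense with the ester or the ring of a second molecule, or acyl transfer to the stabilised carbanion may stay incomplete. The fallback replaces the carbanion by a neutral nucleophile; it sets out from 14 and comes back at 16. Soft enolisation (TBSOTf, Et3N, CH2Cl2, 0 °C) silylates the C4 carbonyl oxygen to a 4-silyloxypyrylium ion, which loses a methyl proton and should give the silyl 2-methylidene-2H-pyran F6. Mukaiyama-type C-acylation at the exocyclic carbon (AcCl, cat. ZnCl2, CH2Cl2, −78 → 0 °C) restores the γ-pyrone and gives 16.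

Step 8. The oxa-Michael equilibrium may be unfavourable, DDQ may oxidatively remove the benzyl ether, or the tricarbonyl may deacetylate on heating. The fallback separates ring closure from oxidation and uses a polar dehydrogenation; it sets out from 12 and comes back at 14. Closure alone (cat. TfOH, CH2Cl2, rt) allows 13 to be isolated. TMSOTf/Et3N converts 13 into the trimethylsilyl dienol ether F7, and Saegusa–Ito oxidation (Pd(OAc)2, MeCN, rt) gives 14.

**Further compounds**
F1 | step 10 | 5-hydroxy-7-methoxy-2-[4-methoxy-3-(4,4,5,5-tetramethyl-1,3,2-dioxaborolan-2-yl)phenyl]-6-methyl-4H-chromen-4-one | COc1ccc(-c2cc(=O)c3c(O)c(C)c(OC)cc3o2)cc1B1OC(C)(C)C(C)(C)O1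
F2 | step 10 | apigenin (purchased) | O=c1cc(-c2ccc(O)cc2)oc2cc(O)cc(O)c12
F3 | step 10 | 5,7-bis(benzyloxy)-2-[4-(benzyloxy)phenyl]-4H-chromen-4-one | O=c1cc(-c2ccc(OCc3ccccc3)cc2)oc2cc(OCc3ccccc3)cc(OCc3ccccc3)c12
F4 | step 10 | 5,7-bis(benzyloxy)-2-[4-(benzyloxy)phenyl]-8-iodo-4H-chromen-4-one | O=c1cc(-c2ccc(OCc3ccccc3)cc2)oc2c(I)c(OCc3ccccc3)cc(OCc3ccccc3)c12
F5 | step 10 | 5,7-bis(benzyloxy)-2-[4-(benzyloxy)phenyl]-8-[5-(5-hydroxy-7-methoxy-6-methyl-4-oxo-4H-chromen-2-yl)-2-methoxyphenyl]-4H-chromen-4-one | COc1ccc(-c2cc(=O)c3c(O)c(C)c(OC)cc3o2)cc1-c1c(OCc2ccccc2)cc(OCc2ccccc2)c2c(=O)cc(-c3ccc(OCc4ccccc4)cc3)oc12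
F6 | step 9 | methyl 6-[4-(benzyloxy)phenyl]-4-[(tert-butyldimethylsilyl)oxy]-2-methylidene-2H-pyran-3-carboxylate | C=C1OC(=CC(O[Si](C)(C)C(C)(C)C)=C1C(=O)OC)c1ccc(OCc2ccccc2)cc1
F7 | step 8 | methyl 2-[4-(benzyloxy)phenyl]-6-methyl-4-[(trimethylsilyl)oxy]-2H-pyran-5-carboxylate (racemic) | CC1=C(C(=O)OC)C(O[Si](C)(C)C)=CC(O1)c1ccc(OCc2ccccc2)cc1
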